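**Retrosynthetic overview**
- Ring C of every flavan unit is closed through its O1–C2 carbon–oxygen bond by an oxidative oxa-Michael (Algar–Flynn–Oyamada) cyclisation of one chalcone. Rings A and B are bought, and ring C is the only skeletal ring built (once, then used three times).
- The resulting flavonol is reduced in one new enantioselective all-cis hydrogenation to a single monomer, tri-O-benzyl-teracacidin, which carries C2, C3 and C4 of all three units.
- Two C4–O operations on this monomer assign the roles: an axial 4β-(2-ethoxyethyl) ether is the ionisable chain-extension donor, and a cis-3,4-cyclic carbonate is the non-ionisable chain end.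
- The two 4β→6 interflavan bonds follow by two successive cation arylations with the same donor (chain end + donor, then dimer + donor).
- The end game is carbonate hydrolysis and hydrogenolysis of nine benzyl ethers.

Assumption: the target is read as epioritin-(4β→6)-epioritin-(4β→6)-epioritin-4α-ol (units 2R,3R,4S / 2R,3R,4S / 2R,3R,4R), and the (R,R) carbene ligand is assumed to give the 2R series (otherwise its mirror image is used).

**Route**

Step 1
Reactants: 1 2,3,4-trihydroxyacetophenone (gallacetophenone)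
Product: 2 1-[3,4-bis(benzyloxy)-2-hydroxyphenyl]ethan-1-one
Conditions: BnBr (2.05 equiv), K2CO3 (2.1 equiv), acetone, reflux
Reagents that add atoms: benzyl bromide, BrCc1ccccc1
Why: Williamson etherification, in which the 2-OH is held in a hydrogen bond to the acetyl carbonyl and is the least acidic, so two equivalents of benzyl bromide alkylate only O3 and O4.

Step 2
Reactants: 2 1-[3,4-bis(benzyloxy)-2-hydroxyphenyl]ethan-1-one; 3 4-(benzyloxy)benzaldehyde
Product: 7 7,8-bis(benzyloxy)-2-[4-(benzyloxy)phenyl]-3-hydroxy-4H-chromen-4-one (flavonol), via aldol adduct 4 (not isolated), via chalcone 5 (not isolated), via trans-dihydroflavonol 6 (not isolated)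
Conditions: KOH (6 equiv), EtOH/THF, rt, 36 h; then 30% aq H2O2 (4 equiv), 0 °C → rt; aq HCl
Reagents that add atoms: hydrogen peroxide, OO
Why: Claisen–Schmidt aldol condensation gives the chalcone, and the Algar–Flynn–Oyamada oxidation then closes ring C through the O1–C2 carbon–oxygen bond (phenoxide oxa-Michael addition) while hydroperoxide installs the C3–O bond and oxidises the dihydroflavonol to the flavonol; with no 6'-substituent the six-membered closure is preferred over aurone formation, and no stereocentre has to be controlled yet.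

Step 3
Reactants: 7 flavonol
Product: 9 (2R,3R,4R)-7,8-bis(benzyloxy)-2-[4-(benzyloxy)phenyl]chromane-3,4-diol (7,8,4'-tri-O-benzyl-teracacidin), via cis-dihydroflavonol 8 (not isolated)
Conditions: H2 (100 bar), Ru(cod)(2-methylallyl)2 (5 mol %), (R,R)-1,3-bis[1-(1-naphthyl)ethyl]imidazolinium tetrafluoroborate (10 mol %), KOtBu (10 mol %), toluene, 25 → 40 °C
Reagents that add atoms: none
Why: Proposed new method: the enantioselective hydrogenation with the chiral catalyst made from Ru(cod)(2-methylallyl)2 and the carbene ligand is extended from flavones to a 3-hydroxyflavone; the catalyst binds one face of the planar pyranone and adds H2 syn across the tetrasubstituted C2=C3 enol double bond (sets C2 as R and places 2-aryl and 3-OH cis, giving 8), and the ketone of 8 is then reduced by axial hydride delivery on that same face, anti to the now axial 3-OH, before the α-hydroxy ketone can epimerise (sets C4, all-cis 2R,3R,4R); the closest known reactions are the hydrogenation of flavones and chromones to cis-flavan-4-ols with this catalyst type and the classical racemic hydrogenation of flavonols over Ni or PtO2 to 2,3-cis-3,4-cis-flavan-3,4-diols, and aryl benzyl ethers are not cleaved by this homogeneous catalyst.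

Step 4
Reactants: 9 tri-O-benzyl-teracacidin
Product: 11 3,4-O-carbonyl derivative of 9 (cis-fused cyclic carbonate), via 4-O-imidazolylcarbonyl ester 10 (not isolated)
Conditions: CDI (1.5 equiv), DMAP (5 mol %), CH2Cl2, 0 °C → rt
Reagents that add atoms: 1,1'-carbonyldiimidazole, O=C(n1ccnc1)n1ccnc1
Why: Cyclic carbonate formation by acyl transfer, in which the equatorial O4 is acylated first and the cis O3 closes the five-membered ring; the ring holds the C4–O bond pseudo-equatorial (out of overlap with the ring A π system) and makes it electron-poor, so this unit should not ionise in steps 6 and 7, and no stereocentre is touched.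

Step 5
Reactants: 9 tri-O-benzyl-teracacidin
Product: 13 (2R,3R,4S)-7,8-bis(benzyloxy)-2-[4-(benzyloxy)phenyl]-4-(2-ethoxyethoxy)chroman-3-ol (4β ether), via flavan-4-yl cation 12 (not isolated)
Conditions: 2-ethoxyethanol (20 equiv), camphorsulfonic acid (10 mol %), 4 Å MS, CH2Cl2, 0 °C → rt; Et3N
Reagents that add atoms: 2-ethoxyethanol, CCOCCO
Why: Acid-catalysed SN1 etherification, in which the benzylic C4–OH ionises to the 7-alkoxy-stabilised cation and the alcohol traps it axially, trans to the 3-OH, giving the 4β ether; its axial C–O bond overlaps with the ring A π system, so 13 is a storable precursor that releases cation 12 again far more easily than the carbonate of 11 ionises (a 4α epimer, if formed, is equally usable because both give the same cation).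

Step 6
Reactants: 13 4β ether donor; 11 cyclic carbonate (4 equiv)
Product: 14 hexa-O-benzyl-epioritin-(4β→6)-epioritin-4α-ol 3,4-carbonate (dimer with free 3-OH in the upper unit)
Conditions: Me3SiOTf (0.2 equiv), CH2Cl2, −78 → −40 °C; Et3N; excess 11 recovered
Reagents that add atoms: none
Why: Lewis-acid-promoted Friedel–Crafts-type flavan-4-yl cation arylation (the standard proanthocyanidin coupling), in which Me3SiOTf ionises only the axial ether of 13 at low temperature, releasing the electrophile 12 of step 5 as a transient; C6 of 11 (ortho to the 7-benzyloxy group and para to O1) is the most nucleophilic free position, and its attack trans to the axial 3-OH sets the new C4 stereocentre as 4β, while the fourfold excess of 11 suppresses self-condensation of the donor.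

Step 7
Reactants: 13 4β ether donor; 14 dimer (2.5 equiv)
Product: 15 nona-O-benzyl-epioritin-(4β→6)-epioritin-(4β→6)-epioritin-4α-ol 3,4-carbonate (trimer)
Conditions: Me3SiOTf (0.2 equiv), CH2Cl2, −78 → −40 °C, slow addition of 13; Et3N; excess 14 recovered
Reagents that add atoms: none
Why: The same cation arylation with the same transient electrophile released from 13, in which the only doubly activated free position of 14 is C6 of its upper unit (C6 of the lower unit is already substituted) and attack again occurs trans to the 3-OH to give the second 4β→6 bond; the excess of 14 and slow addition of the donor limit growth beyond the trimer.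

Step 8
Reactants: 15 trimer carbonate
Product: 16 nona-O-benzyl-epioritin-(4β→6)-epioritin-(4β→6)-epioritin-4α-ol
Conditions: LiOH (4 equiv), THF/H2O (4:1), 0 °C → rt
Reagents that add atoms: none
Why: Carbonate saponification, in which hydroxide attacks the carbonyl carbon and not a stereocentre, so the cis-3,4-diol is released with retention while benzyl ethers and interflavan bonds are stable to base.

Step 9
Reactants: 16 nona-O-benzyl trimer
Product: 17 epioritin-(4β→6)-epioritin-(4β→6)-epioritin-4α-ol (CNP0140823.1)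
Conditions: H2 (1 bar), Pd(OH)2/C (20 wt %), THF/MeOH/H2O (10:10:1), rt; filtration under Ar; Sephadex LH-20
Reagents that add atoms: none
Why: Hydrogenolysis of the nine aryl benzyl ethers under neutral conditions, where aryl–O–CH2Ph cleavage is much faster than loss of the secondary benzylic 4-OH or cleavage of the diarylmethine interflavan bonds, and no stereocentre is involved.

**Compound list**

1 | 2,3,4-trihydroxyacetophenone | CC(=O)c1ccc(O)c(O)c1O | starting material
2 | 1-[3,4-bis(benzyloxy)-2-hydroxyphenyl]ethan-1-one | CC(=O)c1ccc(OCc2ccccc2)c(OCc2ccccc2)c1O | intermediate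
3 | 4-(benzyloxy)benzaldehyde | O=Cc1ccc(OCc2ccccc2)cc1 | starting material
4 | 1-[3,4-bis(benzyloxy)-2-hydroxyphenyl]-3-[4-(benzyloxy)phenyl]-3-hydroxypropan-1-one (racemic aldol adduct) | O=C(CC(O)c1ccc(OCc2ccccc2)cc1)c1ccc(OCc2ccccc2)c(OCc2ccccc2)c1O | intermediate
5 | (2E)-1-[3,4-bis(benzyloxy)-2-hydroxyphenyl]-3-[4-(benzyloxy)phenyl]prop-2-en-1-one (chalcone) | O=C(/C=C/c1ccc(OCc2ccccc2)cc1)c1ccc(OCc2ccccc2)c(OCc2ccccc2)c1O | intermediate
6 | rac-(2R,3R)-7,8-bis(benzyloxy)-2-[4-(benzyloxy)phenyl]-3-hydroxychroman-4-one (trans-dihydroflavonol, racemic, one enantiomer drawn) | c1cc2c(c(OCc5ccccc5)c1OCc5ccccc5)O[C@H](c1ccc(OCc5ccccc5)cc1)[C@@H](O)C2=O | intermediate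
7 | 7,8-bis(benzyloxy)-2-[4-(benzyloxy)phenyl]-3-hydroxy-4H-chromen-4-one (flavonol) | c1cc2c(c(OCc5ccccc5)c1OCc5ccccc5)oc(-c1ccc(OCc5ccccc5)cc1)c(O)c2=O | intermediate
8 | (2R,3S)-7,8-bis(benzyloxy)-2-[4-(benzyloxy)phenyl]-3-hydroxychroman-4-one (cis-dihydroflavonol) | c1cc2c(c(OCc5ccccc5)c1OCc5ccccc5)O[C@H](c1ccc(OCc5ccccc5)cc1)[C@H](O)C2=O | intermediate
9 | (2R,3R,4R)-7,8-bis(benzyloxy)-2-[4-(benzyloxy)phenyl]chromane-3,4-diol (tri-O-benzyl-teracacidin, all-cis) | c1cc2c(c(OCc5ccccc5)c1OCc5ccccc5)O[C@H](c1ccc(OCc5ccccc5)cc1)[C@H](O)[C@@H]2O | intermediate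
10 | 4-O-(imidazol-1-ylcarbonyl) ester of 9 | c1cc2c(c(OCc5ccccc5)c1OCc5ccccc5)O[C@H](c1ccc(OCc5ccccc5)cc1)[C@H](O)[C@@H]2OC(=O)n1ccnc1 | intermediate
11 | 3,4-O-carbonyl derivative of 9 (cis-fused cyclic carbonate, 2-aryl and both ring oxygens on the same face) | c1cc2c(c(OCc5ccccc5)c1OCc5ccccc5)O[C@H](c1ccc(OCc5ccccc5)cc1)[C@H](OC(=O)O6)[C@@H]26 | intermediate
12 | (2R,3R)-7,8-bis(benzyloxy)-2-[4-(benzyloxy)phenyl]-3-hydroxychroman-4-ylium (flavan-4-yl cation, drawn without its counter-ion; formed from 9 in step 5 and the transient electrophile that 13 releases in steps 6 and 7) | c1cc2c(c(OCc5ccccc5)c1OCc5ccccc5)O[C@H](c1ccc(OCc5ccccc5)cc1)[C@H](O)[CH+]2 | intermediate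
13 | (2R,3R,4S)-7,8-bis(benzyloxy)-2-[4-(benzyloxy)phenyl]-4-(2-ethoxyethoxy)chroman-3-ol (4β ether, trans to 3-OH) | c1cc2c(c(OCc5ccccc5)c1OCc5ccccc5)O[C@H](c1ccc(OCc5ccccc5)cc1)[C@H](O)[C@H]2OCCOCC | intermediate
14 | hexa-O-benzyl-epioritin-(4β→6)-epioritin-4α-ol 3,4-carbonate (upper unit 2R, 3-OH cis to 2-aryl, C4 aryl trans to 3-OH; lower unit is 11 substituted at C6) | c5ccccc5COc1ccc([C@H]2Oc3c(ccc(OCc5ccccc5)c3OCc5ccccc5)[C@H](c3cc4c(c(OCc5ccccc5)c3OCc5ccccc5)O[C@H](c3ccc(OCc5ccccc5)cc3)[C@H](OC(=O)O6)[C@@H]46)[C@H]2O)cc1 | intermediate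
15 | nona-O-benzyl-epioritin-(4β→6)-epioritin-(4β→6)-epioritin-4α-ol 3,4-carbonate | c5ccccc5COc1ccc([C@H]2Oc3c(ccc(OCc5ccccc5)c3OCc5ccccc5)[C@H](c3cc4c(c(OCc5ccccc5)c3OCc5ccccc5)O[C@H](c3ccc(OCc5ccccc5)cc3)[C@H](O)[C@H]4c3cc4c(c(OCc5ccccc5)c3OCc5ccccc5)O[C@H](c3ccc(OCc5ccccc5)cc3)[C@H](OC(=O)O6)[C@@H]46)[C@H]2O)cc1 | intermediate
16 | nona-O-benzyl-epioritin-(4β→6)-epioritin-(4β→6)-epioritin-4α-ol | c5ccccc5COc1ccc([C@H]2Oc3c(ccc(OCc5ccccc5)c3OCc5ccccc5)[C@H](c3cc4c(c(OCc5ccccc5)c3OCc5ccccc5)O[C@H](c3ccc(OCc5ccccc5)cc3)[C@H](O)[C@H]4c3cc4c(c(OCc5ccccc5)c3OCc5ccccc5)O[C@H](c3ccc(OCc5ccccc5)cc3)[C@H](O)[C@@H]4O)[C@H]2O)cc1 | intermediate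
17 | epioritin-(4β→6)-epioritin-(4β→6)-epioritin-4α-ol, units (2R,3R,4S)/(2R,3R,4S)/(2R,3R,4R), CNP0140823.1 | Oc1ccc([C@H]2Oc3c(ccc(O)c3O)[C@H](c3cc4c(c(O)c3O)O[C@H](c3ccc(O)cc3)[C@H](O)[C@H]4c3cc4c(c(O)c3O)O[C@H](c3ccc(O)cc3)[C@H](O)[C@@H]4O)[C@H]2O)cc1 | target

**Step count and risks**

Total step count: 9. Longest linear sequence: 8 (steps 1, 2, 3, 4 or 5, 6, 7, 8, 9).

Three steps most likely to fail:

Step 3 (the proposed new hydrogenation). The tetrasubstituted, 3-oxygenated double bond and the acidic enol have not been shown with this catalyst, and the cis ketone 8 could epimerise before it is reduced. The fallback uses known chemistry and replaces asymmetric catalysis by racemic reduction plus resolution. It sets out from 7: the long-known heterogeneous flavonol hydrogenation (H2 4 bar, PtO2, EtOAc/EtOH, rt; aryl benzyl ethers are far more stable over PtO2 than over Pd/C) gives the racemic all-cis diol F1. Preparative chiral supercritical-fluid chromatography on an amylose tris(3,5-dimethylphenylcarbamate) phase then separates the wanted enantiomer from the (2S,3S,4S) mirror-image diol F2. The fallback comes back to the route at 9.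

Step 6 (first coupling). The carbonate of 11 might still ionise under the oxophilic Lewis acid, or C6 of the pyrogallol-type ring A might be too weak a nucleophile, so that O-linked or self-condensed products result. The fallback switches from oxophilic to thiophilic activation, which leaves every C4–O function untouched. It sets out from 9: phenylmethanethiol with catalytic BF3·OEt2 in CH2Cl2 at −20 °C gives the 4β-benzylsulfanyl donor F3. AgBF4 in CH2Cl2/THF at −20 → 0 °C then couples F3 with excess 11. The fallback comes back at 14.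

Step 7 (second coupling). The precious dimer must be used in excess, and donor self-condensation or growth to tetramer may still dominate. The fallback blocks the donor's own nucleophilic site. It sets out from 13: N-bromosuccinimide in CH2Cl2 at −20 °C gives the 6-bromo donor F4. F4 (1.3 equiv) is coupled with 14 (1 equiv) under Me3SiOTf at −78 → −40 °C to the bromo trimer carbonate F5, and LiOH in THF/H2O gives the bromo trimer diol F6. Hydrogenolysis (H2, Pd(OH)2/C, Et3N, THF/MeOH) then removes the C–Br bond together with the nine benzyl ethers. The fallback comes back at 17.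

**Further compounds**

F1 | step 3 | racemic all-cis diol (1:1 mixture of 9 and F2) | c1cc2c(c(OCc5ccccc5)c1OCc5ccccc5)O[C@H](c1ccc(OCc5ccccc5)cc1)[C@H](O)[C@@H]2O.c1cc2c(c(OCc5ccccc5)c1OCc5ccccc5)O[C@@H](c1ccc(OCc5ccccc5)cc1)[C@@H](O)[C@H]2O
F2 | step 3 | (2S,3S,4S)-7,8-bis(benzyloxy)-2-[4-(benzyloxy)phenyl]chromane-3,4-diol (mirror image of 9) | c1cc2c(c(OCc5ccccc5)c1OCc5ccccc5)O[C@@H](c1ccc(OCc5ccccc5)cc1)[C@@H](O)[C@H]2O
F3 | step 6 | (2R,3S,4S)-7,8-bis(benzyloxy)-2-[4-(benzyloxy)phenyl]-4-(benzylsulfanyl)chroman-3-ol (4β-benzylsulfanyl donor) | c1cc2c(c(OCc5ccccc5)c1OCc5ccccc5)O[C@H](c1ccc(OCc5ccccc5)cc1)[C@H](O)[C@H]2SCc1ccccc1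
F4 | step 7 | (2R,3R,4S)-7,8-bis(benzyloxy)-2-[4-(benzyloxy)phenyl]-6-bromo-4-(2-ethoxyethoxy)chroman-3-ol (6-bromo donor) | Brc1cc2c(c(OCc5ccccc5)c1OCc5ccccc5)O[C@H](c1ccc(OCc5ccccc5)cc1)[C@H](O)[C@H]2OCCOCC
F5 | step 7 | 15 carrying bromine at C6 of the upper unit (bromo trimer carbonate) | c5ccccc5COc1ccc([C@H]2Oc3c(cc(Br)c(OCc5ccccc5)c3OCc5ccccc5)[C@H](c3cc4c(c(OCc5ccccc5)c3OCc5ccccc5)O[C@H](c3ccc(OCc5ccccc5)cc3)[C@H](O)[C@H]4c3cc4c(c(OCc5ccccc5)c3OCc5ccccc5)O[C@H](c3ccc(OCc5ccccc5)cc3)[C@H](OC(=O)O6)[C@@H]46)[C@H]2O)cc1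
F6 | step 7 | 16 carrying bromine at C6 of the upper unit (bromo trimer diol) | c5ccccc5COc1ccc([C@H]2Oc3c(cc(Br)c(OCc5ccccc5)c3OCc5ccccc5)[C@H](c3cc4c(c(OCc5ccccc5)c3OCc5ccccc5)O[C@H](c3ccc(OCc5ccccc5)cc3)[C@H](O)[C@H]4c3cc4c(c(OCc5ccccc5)c3OCc5ccccc5)O[C@H](c3ccc(OCc5ccccc5)cc3)[C@H](O)[C@@H]4O)[C@H]2O)cc1
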